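**The decision.** Spend your care on how the first step, starting material to intermediate A, answers to temperature, and none on the charge. Ochre is colder than both earlier runs, at 5 °C.

| flask | starting material | temperature | remark | time |
|---|---|---|---|---|
| zeta | 0.28 M | 18 °C | run made earlier |  |
| delta | 0.44 M | 45 °C | run made earlier |  |
| ochre | 0.20 M | 5 °C |  | 20 min |
| grey | 0.20 M | 30 °C |  | 20 min |
| red | 0.20 M | 55 °C |  | 20 min |

| run | time / min | intermediate B / % | starting material / % | target / % | intermediate C / % | intermediate A / % |
|---|---|---|---|---|---|---|
| zeta | 1.00 | 0 | 90.5 | 0 | 0 | 9.2 |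
| zeta | 2.00 | 0.6 | 82.5 | 0.1 | 0 | 16.1 |
| zeta | 3.00 | 2.8 | 74.5 | 1.0 | 1.0 | 22.7 |
| zeta | 6.00 | 8.2 | 55.6 | 0 | 2.3 | 33.6 |
| zeta | 12.0 | 18.2 | 30.7 | 2.8 | 10.8 | 38.6 |
| delta | 0.250 | 7.0 | 58.0 | 0 | 0.9 | 32.7 |
| delta | 0.833 | 20.5 | 16.6 | 6.7 | 20.8 | 34.9 |
| delta | 1.50 | 14.4 | 4.6 | 30.9 | 33.4 | 18.1 |
| delta | 2.00 | 8.1 | 1.9 | 50.4 | 30.6 | 8.9 |
| delta | 3.00 | 2.6 | 0 | 78.5 | 16.8 | 2.0 |

(standard deviation of a reading: 0.5 percentage points)

1. which of these there is most of at the end, counted by the starting material in it, ochre (intermediate A / starting material / intermediate B / intermediate C / target)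
2. which of these there is most of at the end, counted by the starting material in it, grey (intermediate A / starting material / intermediate B / intermediate C / target)
3. which of these there is most of at the end, counted by the starting material in it, red (intermediate A / starting material / intermediate B / intermediate C / target)
4. amount of the one of these that there is most of at the end, in percent of the starting material charged, ochre
5. amount of the one of these that there is most of at the end, in percent of the starting material charged, grey
6. amount of the one of these that there is most of at the end, in percent of the starting material charged, red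

- a reading or a percentage of target counts all its forms, free or not

**The charge.** Which concentration sets the order of the rate? Try c(starting material). In the zeta run, minus the logarithm of the fraction left, divided by time, gives 0.0998 min⁻¹ at 1.00 min. It gives 0.0984 min⁻¹ at 12.0 min, when c(starting material) stands at 30.7% of its charge. The two agree, so the step is first order, and you may carry the constant from 0.28 M to 0.20 M unchanged.

**The temperature.** Used uncorrected in ochre, the zeta constant leaves 14.0% of starting material after 20 min. The delta run offers two readings for the correction. The reading at 0.833 min gives 2.16 min⁻¹, and the one at 1.50 min gives 2.05 min⁻¹.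

**The number.** My own reckoning takes the first of these. The temperature sensitivity of the first step, its activation energy, read from the two constants of the runs, is 88.0 kJ mol⁻¹. Ochre's constant is then 0.0180 min⁻¹, which leaves 69.8%. The other delta reading gives 69.1%. Either way the survivor exceeds the rest of the charge, so starting material leads.

**The forecast.** It names starting material at 70% (66% to 74%) for ochre, target at 93% (87% to 97%) for grey, and target at 99.5% (96% to 100%) for red. Its ground: “I assumed first-order steps, so concentration has no effect”.

**The flask.** Ochre holds starting material at 69.8%, grey target at 93.3%, and red target at 100%, crystals counted in target.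

    starting material → intermediate A (k = 3.00 × 10⁻⁴ s⁻¹, Ea = 88.0 kJ mol⁻¹)
    intermediate B → intermediate C (k = 3.90 × 10⁻⁴ s⁻¹, Ea = 89.0 kJ mol⁻¹)
    intermediate C → target (k = 2.60 × 10⁻⁴ s⁻¹, Ea = 80.0 kJ mol⁻¹)
    crystals ⇌ target, rate k4*(cs4 - [target]) while solid is left; crystals form when [target] > cs4 (solubility = 0.180 M, k = 0.0470 s⁻¹)
    intermediate A → intermediate B (k = 2.70 × 10⁻⁴ s⁻¹, Ea = 86.0 kJ mol⁻¹)
    (constants at 5 °C)

**The comparison.** In ochre, the asked 20 min is about half of the 39 min half-life of the first step, and the constant reckoned for ochre from 88.0 kJ mol⁻¹ was 0.0180 min⁻¹. Carried to grey, 88.0 kJ mol⁻¹ gives 0.415 min⁻¹, hence 1.58% left at 10.0 min, and grey then holds 1.58% of starting material.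

The readings were computed on assumed constants, noise included.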